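## Retrosynthetic overview

1. Flemistrictin D 14 ⇐ bis-MOM ketone 13 (acetal cleavage) ⇐ bis-MOM chromene 8 + Weinreb amide 10 (C6–C(=O) bond by directed ortho-metalation at the only aromatic CH) ⇐ hydroquinone 7 ⇐ pyranoquinone 6 (change of oxidation level).
2. Key disconnection: the pyran ring of 6 is opened at O1–C2 (retro-oxa-6π) and at C4–C4a (retro-Knoevenagel) to 2-hydroxy-6-methoxy-1,4-benzoquinone 3 and 3-methylbut-2-enal 4; 3 ⇐ 2,6-dimethoxy-1,4-benzoquinone 1 by hydrolysis of one of two equivalent vinylogous esters.
3. Enabling feature: the oxygens on C5 and C8 are para on the benzene ring, so this ring is the reduced form of a para-quinone in which O1–C8a=C4a–C5=O is a vinylogous acid; C4a is then a 1,3-dicarbonyl-type nucleophile and, after condensation, the C8a oxygen is the carbonyl terminus of a 1-oxatriene that ends at C2.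
4. Order of rings: the carbocycle is bought as quinone 1; the 2H-pyran ring is formed in step 2; the benzene ring is re-established by reduction in step 3; the target has no stereocentre, and each later bond is made at the only position left open.

Key step: step 2

## Route

Step 1
Reactants: 1 2,6-dimethoxy-1,4-benzoquinone
Product: 3 2-hydroxy-6-methoxy-1,4-benzoquinone, via sodium quinonolate 2 (not isolated)
Conditions: 1 M aq NaOH (2.2 equiv), THF, 0 °C to rt, argon; then 2 M aq HCl to pH 2
Reagents that add atoms: sodium hydroxide, [Na+].[OH-]
Why: Vinylogous ester saponification (conjugate addition–elimination of hydroxide at one of the two equivalent methoxy-bearing carbons) should release methanol and hold the product as the delocalised anion 2, whose charge shields the second methoxy group from a further substitution until acid liberates 3.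

Step 2
Reactants: 3 2-hydroxy-6-methoxy-1,4-benzoquinone; 4 3-methylbut-2-enal
Product: 6 7-methoxy-2,2-dimethyl-2H-chromene-5,8-dione, via oxatriene 5 (not isolated)
Conditions: 4 (3 equiv), pyridine, 90 °C, argon
Reagents that add atoms: none
Why: Under pyridine base catalysis the only enolic carbon of 3 (C3, between the hydroxyl-bearing carbon and the C4 carbonyl, the later C4a) should add to the aldehyde carbon of 4 and lose water (Knoevenagel condensation) to give the cross-conjugated 1-oxatriene 5, which closes by a thermal disrotatory oxa-6π electrocyclisation in which the oxygen of the former hydroxyl group bonds to the dimethyl-substituted alkene terminus, so that C4–C4a and then O1–C2 are formed in one operation. The closest known reaction type is the formal [3+3] annulation of 2-hydroxy-1,4-naphthoquinone and related 2-hydroxy-1,4-benzoquinones with β,β-disubstituted enals to 2H-pyranoquinones. The one ring that is closed, the 2H-pyran, closes in the pericyclic six-electron mode: its six atoms O1, C2, C3, C4, C4a and C8a are exactly the O=C–C=C–C=C array of 5, so no ionic exo or endo cyclisation is involved. No stereocentre is created, because C2 carries two methyl groups and the new C3=C4 alkene is held cis by the ring. The step needs bond formation at C3 of 3 and not at C5, 1,2-addition to the enal and not conjugate addition, and closure through the C2 oxygen (para-quinone 6) and not through the C4 oxygen (ortho-quinone isomer). The first is secured by the enol character of C3 alone, the second by the two β-methyl groups of 4, and the third by the greater stability of the para-quinone, which keeps two vinylogous ester units and to which the reversible ring opening of a non-aromatic 2H-pyran at 90 °C should funnel the material, while a tertiary amine base cannot displace the methoxy group.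

Step 3
Reactants: 6 7-methoxy-2,2-dimethyl-2H-chromene-5,8-dione
Product: 7 7-methoxy-2,2-dimethyl-2H-chromene-5,8-diol
Conditions: Na2S2O4 (3 equiv), EtOAc/H2O, rt, argon; crude 7 used at once
Reagents that add atoms: none
Why: Dithionite reduction of a para-quinone to its hydroquinone adds only two hydrogens, leaves the C3=C4 alkene untouched and re-establishes the aromatic ring of the target (quinone reduction).

Step 4
Reactants: 7 7-methoxy-2,2-dimethyl-2H-chromene-5,8-diol
Product: 8 7-methoxy-5,8-bis(methoxymethoxy)-2,2-dimethyl-2H-chromene
Conditions: MOMCl (3 equiv), iPr2NEt (4 equiv), CH2Cl2, 0 °C to rt, argon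
Reagents that add atoms: chloromethyl methyl ether, COCCl
Why: Williamson-type O-alkylation of both phenols by the highly reactive α-chloro ether should cap the air-sensitive hydroquinone as acetal ethers that withstand organolithium bases and act as ortho-directing groups in step 6.

Step 5
Reactants: 9 3-phenylpropanoyl chloride
Product: 10 N-methoxy-N-methyl-3-phenylpropanamide
Conditions: MeNH(OMe)·HCl (1.1 equiv), pyridine (2.2 equiv), CH2Cl2, 0 °C to rt
Reagents that add atoms: N,O-dimethylhydroxylamine hydrochloride, CNOC.Cl
Why: Nucleophilic acyl substitution of the acid chloride by the liberated hydroxylamine (Schotten–Baumann-type amide formation) should give the Weinreb amide cleanly.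

Step 6
Reactants: 8 7-methoxy-5,8-bis(methoxymethoxy)-2,2-dimethyl-2H-chromene; 10 N-methoxy-N-methyl-3-phenylpropanamide
Product: 13 1-[7-methoxy-5,8-bis(methoxymethoxy)-2,2-dimethyl-2H-chromen-6-yl]-3-phenylpropan-1-one, via aryllithium 11 (not isolated), via tetrahedral lithium adduct 12 (not isolated)
Conditions: n-BuLi (1.2 equiv), THF, −78 to −10 °C; then 10 (1.5 equiv), −78 °C to rt; then H2O
Reagents that add atoms: none
Why: Directed ortho-metalation should remove the only aromatic hydrogen, which lies between the C5 methoxymethoxy and C7 methoxy groups, and aryllithium 11 then adds once to the Weinreb amide to give the chelated adduct 12 (one transient, racemic stereocentre) that collapses to the ketone only on aqueous work-up (Weinreb ketone synthesis).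

Step 7
Reactants: 13 1-[7-methoxy-5,8-bis(methoxymethoxy)-2,2-dimethyl-2H-chromen-6-yl]-3-phenylpropan-1-one
Product: 14 Flemistrictin D
Conditions: 2 M HCl in MeOH (degassed), 40 °C, argon
Reagents that add atoms: none
Why: Acid-catalysed acetal exchange with methanol should cleave both aryl methoxymethyl ethers as dimethoxymethane under conditions that the 2,2-dimethyl-2H-chromene and the aryl methyl ether tolerate, the freed C5 hydroxyl then being held by a hydrogen bond to the ketone (acetal cleavage).

## Compound list

1 | 2,6-dimethoxy-1,4-benzoquinone | COC1=CC(=O)C=C(OC)C1=O | starting material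
2 | sodium 5-methoxy-3,6-dioxocyclohexa-1,4-dien-1-olate | COC1=CC(=O)C=C([O-])C1=O.[Na+] | intermediate
3 | 2-hydroxy-6-methoxy-1,4-benzoquinone | COC1=CC(=O)C=C(O)C1=O | intermediate
4 | 3-methylbut-2-enal | CC(C)=CC=O | starting material
5 | (3Z)-6-methoxy-3-(3-methylbut-2-en-1-ylidene)cyclohex-5-ene-1,2,4-trione | COC1=CC(=O)/C(=C/C=C(C)C)C(=O)C1=O | intermediate
6 | 7-methoxy-2,2-dimethyl-2H-chromene-5,8-dione | COC1=CC(=O)C2=C(OC(C)(C)C=C2)C1=O | intermediate
7 | 7-methoxy-2,2-dimethyl-2H-chromene-5,8-diol | COc1cc(O)c2C=CC(C)(C)Oc2c1O | intermediate
8 | 7-methoxy-5,8-bis(methoxymethoxy)-2,2-dimethyl-2H-chromene | COCOc1cc(OC)c(OCOC)c2OC(C)(C)C=Cc12 | intermediate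
9 | 3-phenylpropanoyl chloride | O=C(Cl)CCc1ccccc1 | starting material
10 | N-methoxy-N-methyl-3-phenylpropanamide | CON(C)C(=O)CCc1ccccc1 | intermediate
11 | [7-methoxy-5,8-bis(methoxymethoxy)-2,2-dimethyl-2H-chromen-6-yl]lithium | [Li]c1c(OC)c(OCOC)c2OC(C)(C)C=Cc2c1OCOC | intermediate
12 | lithium 1-[7-methoxy-5,8-bis(methoxymethoxy)-2,2-dimethyl-2H-chromen-6-yl]-1-[methoxy(methyl)amino]-3-phenylpropan-1-olate (racemic) | CON(C)C([O-])(CCc1ccccc1)c1c(OC)c(OCOC)c2OC(C)(C)C=Cc2c1OCOC.[Li+] | intermediate
13 | 1-[7-methoxy-5,8-bis(methoxymethoxy)-2,2-dimethyl-2H-chromen-6-yl]-3-phenylpropan-1-one | COCOc1c(C(=O)CCc2ccccc2)c(OC)c(OCOC)c2OC(C)(C)C=Cc12 | intermediate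
14 | Flemistrictin D, 1-(5,8-dihydroxy-7-methoxy-2,2-dimethyl-2H-chromen-6-yl)-3-phenylpropan-1-one | COc1c(O)c2c(c(O)c1C(=O)CCc1ccccc1)C=CC(C)(C)O2 | target

## Step count and risks

Total step count: 7. Longest linear sequence: 6 (steps 1, 2, 3, 4, 6 and 7; step 5 is a one-step side branch).

Steps most likely to fail:

1. Step 2 (key step). The hydroxyquinone may add as a nucleophile to a second quinone molecule or to product 6 faster than it condenses with the aldehyde in hot pyridine, and part of oxatriene 5 may close through the C4 oxygen. The fallback sets out from 3 and comes back at 6. C-Alkylation of 3 (LiH, DMSO; then 1-bromo-3-methylbut-2-ene, rt) should give 2-hydroxy-6-methoxy-3-(3-methylbut-2-en-1-yl)-1,4-benzoquinone F1. DDQ (1.1 equiv) in benzene at rt should then abstract hydride from the doubly activated methylene of F1 and, after loss of the hydroxyl proton, deliver the same oxatriene 5 at room temperature, without base and at low stationary concentration. Oxatriene 5 then electrocyclises to 6 (dehydrogenative cyclisation of a 2-hydroxy-3-prenylquinone).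

2. Step 1. Hydroxide may also add to the unsubstituted ring carbons and start redox disproportionation and ring degradation, and a second substitution to the 2,6-dihydroxyquinone may follow on warming. The fallback sets out from 1 and comes back at 3. Na2S2O4 (EtOAc/H2O, rt) should reduce 1 to 2,6-dimethoxybenzene-1,4-diol F2. AlCl3 (1.1 equiv) and pyridine in CH2Cl2 at reflux, followed by aq HCl, should cleave exactly one methyl ether, because AlCl3 bridges the C1 oxygen and one neighbouring methoxy oxygen and the catechol unit formed resists a second cleavage, giving 6-methoxybenzene-1,2,4-triol F3. Ag2O in Et2O should oxidise the para-dihydroxy pair of F3 to 3.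

3. Step 6. The doubly flanked aryllithium 11 may act as a base toward the α-methylene of amide 10, or acyl transfer at this hindered carbon may be slow, so that 8 is returned on work-up. The fallback sets out from 8 and comes back at 13. Lithiation as in step 6 and quenching with N,N-dimethylformamide, which cannot be enolised, should give 7-methoxy-5,8-bis(methoxymethoxy)-2,2-dimethyl-2H-chromene-6-carbaldehyde F4. PhCH2CH2MgBr (THF, 0 °C; then H2O) should add to the aldehyde to give racemic 1-[7-methoxy-5,8-bis(methoxymethoxy)-2,2-dimethyl-2H-chromen-6-yl]-3-phenylpropan-1-ol F5. IBX in DMSO at rt should oxidise this benzylic alcohol to ketone 13.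

## Further compounds

F1 | step 2 | 2-hydroxy-6-methoxy-3-(3-methylbut-2-en-1-yl)-1,4-benzoquinone | COC1=CC(=O)C(CC=C(C)C)=C(O)C1=O
F2 | step 1 | 2,6-dimethoxybenzene-1,4-diol | COc1cc(O)cc(OC)c1O
F3 | step 1 | 6-methoxybenzene-1,2,4-triol | COc1cc(O)cc(O)c1O
F4 | step 6 | 7-methoxy-5,8-bis(methoxymethoxy)-2,2-dimethyl-2H-chromene-6-carbaldehyde | COCOc1c(C=O)c(OC)c(OCOC)c2OC(C)(C)C=Cc12
F5 | step 6 | 1-[7-methoxy-5,8-bis(methoxymethoxy)-2,2-dimethyl-2H-chromen-6-yl]-3-phenylpropan-1-ol (racemic) | COCOc1c(C(O)CCc2ccccc2)c(OC)c(OCOC)c2OC(C)(C)C=Cc12
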